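## Analysis of the target

CNP0174261.1 is a benzodioxane neolignan built from three rings. Ring B is a 2,3-dihydro-1,4-dioxine fused to ring A. Its C2 (Cα) carries the 3,4-dihydroxy-5-methoxyphenyl ring C, and its C3 (Cβ) carries CH2OH (Cγ). Ring A also bears a methoxy group at C5 and an (E)-3-hydroxyprop-1-enyl chain at C7.

The only stereocentres are the neighbouring Cα (S) and Cβ (R). Reading the SMILES places the aryl and hydroxymethyl groups on the same face, so the target is the cis-benzodioxane, the less stable of the two diastereomers.

Ring B is unsymmetrical with respect to ring A. The oxygen on Cβ is the ring A oxygen flanked by the methoxy-bearing carbon, and the oxygen on Cα is the one next to an unsubstituted ring carbon. The two catechol oxygens of ring A therefore have to be told apart.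

The sensitive groups are the free catechol of ring C (oxidised in base), the p-hydroxybenzyl aryl ether at Cα (reversible quinone methide formation would drain cis into trans), the cinnamyl alcohol (ionises in acid) and the E-alkene.

The difficulty is to set a contra-thermodynamic cis relationship at a benzylic centre in one absolute sense, with the right orientation of ring B, and to unmask phenols and allylic alcohol at the end without acid or base.

The strategy rests on the chain Cα–Cβ–Cγ–O(H). Bonding this oxygen back to Cα gives a 2-aryl-3-aryloxyoxetane. In that oxetane the ring A oxygen destined for Cα sits in position for a 6-exo displacement at Cα, which converts the strained ring into ring B.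

## Retrosynthetic reasoning

**22 ⇒ 21.** The last bonds touched are the C–O bonds of the ester and of the protecting groups. One excess-hydride reduction converts the methyl enoate of 21 into the allylic alcohol and removes both pivalates. The catechol and the p-hydroxybenzyl ether then exist only in the final flask, at low temperature and without base or strong acid.

**21 ⇒ 19 + 20.** The side-chain C=C bond is cut. A stabilised ylide (20) on aldehyde 19 gives the E-alkene under thermodynamic control. The chain cannot be present earlier, because a styrene or cinnamate would quench the excited aldehyde of the photochemical step.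

**19 ⇒ 18 ⇒ 17.** These are oxidation-level and protecting-group changes on the ring A carbon. It is carried as a silylated benzylic alcohol (17), freed to diol 18 and oxidised selectively at the benzylic position to 19. An aldehyde on ring A would itself be excited in the key step.

**17 ⇒ 16 ⇒ 15.** Ring B is opened at the Cα–O(ring A) bond and Cα is reconnected to the oxygen on Cγ, which makes 17 the ring-expanded isomer of oxetane phenol 16. In the forward direction the phenol attacks Cα from the back while the acid-activated oxetane oxygen leaves. This bond is chosen because it is the benzylic one, and an invertive displacement on the strained ring turns a cis-oxetane into the cis-benzodioxane. Ring strain drives the step under mild acid, and the acyl groups on ring C keep Cα from ionising. 16 comes from 15 by removing only the aryl silyl ether.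

**15 ⇒ 14.** No catalyst is known that controls the absolute sense of this photocycloaddition. The single enantiomer 15 is therefore taken from racemic 14 on a chiral stationary phase, directly after the key step, so that no later reagent is spent on the wrong enantiomer.

**14 ⇒ 3 + 13.** The Cα–Cβ and Cγ–O bonds are cut together. This separates ring C (aldehyde 3) from ring A (aryl vinyl ether 13), and these are exactly the two bonds a carbonyl–alkene photocycloaddition makes.
- The carbonyl carbon ends up on the oxygen-bearing vinyl carbon, a connectivity that polar chemistry of a vinyl ether does not give.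
- The step gains the C–C bond, both stereocentres in their relative configuration and the Cγ oxygen.
- The orientation of ring B is already fixed, because the vinyl group sits on the ring A oxygen that stays on Cβ.
- The forward reaction must deliver the 3-aryloxy regiochemistry, favour the cis isomer and excite only the aldehyde.

**3 ⇒ 1 + 2.** Both phenols of 1 are acylated with 2. Acyl groups, unlike ethers, keep the ring from becoming a strong donor.

**13 ⇒ 12 ⇒ 9 ⇒ 7 ⇒ 6 ⇒ 4 + 5.** 13 is cut at the phenolic O–Si bond to 12, and 12 at the aryl C–O bond to bromide 9 (bromine–lithium exchange, borylation, oxidation). 9 goes back through alcohol 7 to aldehyde 6, the O-vinyl ether of 4 made with 5. Compound 4 is used rather than catechol 1 because it has a single phenol, so the vinyl group can only sit on the correct oxygen, and bromine marks the place of the second oxygen. Differentiating the hydroxyls of 1 by silylation would put a silyl ether beside a free phenoxide during the basic vinylation. O-to-O silyl migration could then move the vinyl group to the wrong oxygen and reverse the orientation of ring B.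

## Alternatives that were turned down

**Alternative 1:** Ring B is cut at the Cβ–O bond. The precursor would be epoxy phenol A2, in which Cα already carries its ring A aryl ether and Cβ–Cγ is a terminal epoxide. With base the neighbouring ring A phenoxide attacks the internal epoxide carbon Cβ with inversion (6-exo-tet), closes ring B and frees the Cγ hydroxyl to give cinnamate A1.
- For it: the inversion is at a non-benzylic carbon, so no cation can form; both centres of A2 can come from asymmetric catalysis, so nothing is lost in a resolution; A1 already has the three-carbon chain.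
- Against it: the 6-exo path must beat 7-endo attack at the unhindered terminal carbon, while Cβ is secondary and β to the Cα–O bond, and the phenoxide is conjugated to the acrylate para to it and so a weak nucleophile.
- Against it: A2 needs the benzylic Cα–O–aryl bond made with defined configuration next to an epoxide on an electron-rich MOM-protected ring C, where substitution tends to ionise.
- Against it: the ring A hydroxyls must be differentiated on a base-sensitive cinnamate, and the MOM ethers need acid at the end, beside the cinnamyl alcohol and the cis benzylic ether.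
- Comparison: this alternative is stronger on absolute stereocontrol and on avoiding a resolution. The chosen route offers a shorter way to the cyclisation precursor (C–C bond and both centres in one step) and acyl protection that falls in the same hydride step that makes the allylic alcohol.

**Alternative 2:** Ring B is cut between the ring A carbon and the oxygen on Cα. Bromo alcohol A4, with ring A derived from 4 and both stereocentres in place, would be cyclised with CuI, a phenanthroline ligand and Cs2CO3. The benzylic Cα alkoxide is arylated at the neighbouring C–Br carbon to give A3.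
- For it: no bond to Cα or Cβ is broken, so the cis relationship of A3 is simply the relative configuration of A4 and cannot leak by ionisation. Bromine marks which ring A position becomes the Cα oxygen. On security at the benzylic centre it is stronger than the chosen route.
- Against it: a hindered secondary benzylic alkoxide must couple with an electron-rich aryl bromide in hot carbonate, where oxidation of the carbinol and hydrodebromination compete.
- Against it: A4 needs the anti arrangement of Cα–OH and Cβ–OAr in one absolute sense, which means an auxiliary-controlled aldol and several linear steps before ring closure.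
- Against it: the acetal and MOM groups of A3 are unmasked by acid, and the side chain is still to be built.
- Comparison: it is longer and less convergent up to ring closure. The chosen route pays for its convergence with a resolution.

**Alternative 3:** Both ring B C–O bonds, at Cα and at the ring A carbon, are cut. Bromophenol A7 and trans-(2R,3R)-epoxide A6 would react in one flask. The phenoxide opens the epoxide at benzylic Cα with inversion, and the freed Cβ alkoxide is arylated at the adjacent C–Br carbon under CuI catalysis to give aldehyde A5.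
- For it: the highest convergence of the four strategies, an epoxide available in one absolute sense by asymmetric epoxidation, no resolution and probably the fewest steps. On step economy and absolute control it is stronger than the chosen route.
- Against it: under base the phenoxide has no strong reason to prefer Cα over Cβ, and Lewis-acid help on the electron-rich MOM-protected ring C invites ionisation and loss of the inversion.
- Against it: the C–Br carbon of A7 is flanked by two oxygen substituents, which slows the copper step; the free aldehyde must survive hot carbonate; MOM removal again needs acid.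
- Comparison: the chosen route fixes the orientation of ring B covalently before either stereocentre exists. Its inversion at Cα is intramolecular, on a strained ring with an acyl-deactivated benzylic carbon, under mild acid at room temperature. Its final unmasking needs neither acid nor base.

Key step: step 7

Remark on numbering: the benzodioxane is numbered O1, C2 (Cα, aryl), C3 (Cβ, CH2OH), O4, with OMe at C5 and the ring A carbon substituent at C7; in this numbering the target is (2S,3R), cis. The oxetane is numbered O1, C2 (Cα), C3 (Cβ), C4 (Cγ). TBS = tert-butyldimethylsilyl.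

Assumption: the chromatographic separation of enantiomers is counted as a step; which eluted enantiomer is (2R,3R) is to be settled by anomalous-dispersion X-ray analysis of a crystalline derivative.

## Route

Step 1
Reactants: 1 5-hydroxyvanillin (3,4-dihydroxy-5-methoxybenzaldehyde); 2 pivaloyl chloride
Product: 3 3-methoxy-4,5-bis(pivaloyloxy)benzaldehyde
Conditions: PivCl (2.5 equiv), Et3N (3 equiv), DMAP (5 mol%), CH2Cl2, 0 °C to rt
Reagents that add atoms: pivaloyl chloride 2, CC(C)(C)C(=O)Cl
Why: DMAP-catalysed O-acylation of both phenols; the acyl groups weaken the donor character of the ring so that the aldehyde keeps an n,π*-type triplet and Cα later resists ionisation.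

Step 2
Reactants: 4 5-bromovanillin (3-bromo-4-hydroxy-5-methoxybenzaldehyde); 5 vinyl acetate
Product: 6 3-bromo-5-methoxy-4-(vinyloxy)benzaldehyde
Conditions: vinyl acetate (3 equiv), [Ir(cod)Cl]2 (2 mol%), Na2CO3 (0.6 equiv), toluene, 100 °C
Reagents that add atoms: vinyl acetate 5, CC(=O)OC=C
Why: Iridium-catalysed transfer vinylation of a phenol (phenoxide adds to coordinated vinyl acetate, then acetate is eliminated); 4 has one phenol only, so the vinyl group can only reach the oxygen that will carry Cβ.

Step 3
Reactants: 6 3-bromo-5-methoxy-4-(vinyloxy)benzaldehyde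
Product: 7 [3-bromo-5-methoxy-4-(vinyloxy)phenyl]methanol
Conditions: NaBH4, MeOH/THF, 0 °C
Reagents that add atoms: none
Why: Borohydride reduction of the aryl aldehyde; the aryl vinyl ether and the aryl bromide are inert to hydride and to the basic medium.

Step 4
Reactants: 7 [3-bromo-5-methoxy-4-(vinyloxy)phenyl]methanol; 8 tert-butyldimethylsilyl chloride
Product: 9 3-bromo-5-methoxy-4-(vinyloxy)benzyl TBS ether
Conditions: TBSCl, imidazole, DMF, rt
Reagents that add atoms: tert-butyldimethylsilyl chloride 8, CC(C)(C)[Si](C)(C)Cl
Why: Standard silylation under non-acidic conditions that spare the vinyl ether; it removes the O–H before the organolithium step.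

Step 5
Reactants: 9 3-bromo-5-methoxy-4-(vinyloxy)benzyl TBS ether
Product: 12 5-(TBS-oxymethyl)-3-methoxy-2-(vinyloxy)phenol, via aryllithium 10 (not isolated), via dimethyl arylboronate 11 (not isolated)
Conditions: n-BuLi (1.1 equiv), THF, −78 °C; B(OMe)3, −78 to 0 °C; then 30% H2O2, aq. NaOH, 0 °C; work-up at pH 7
Reagents that add atoms: hydrogen peroxide, OO
Why: Bromine–lithium exchange, borylation and boronate oxidation (1,2-aryl shift from boron to oxygen) put the second oxygen exactly where bromine was; at −78 °C exchange is faster than any attack on the vinyl ether. The phenol is kept neutral and silylated at once, because 2-(vinyloxy)phenols close to cyclic acetals with acid.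

Step 6
Reactants: 12 5-(TBS-oxymethyl)-3-methoxy-2-(vinyloxy)phenol; 8 tert-butyldimethylsilyl chloride
Product: 13 3-(TBS-oxy)-5-methoxy-4-(vinyloxy)benzyl TBS ether (ring A aryl vinyl ether)
Conditions: TBSCl, imidazole, DMF, rt; chromatography on Et3N-deactivated silica
Reagents that add atoms: tert-butyldimethylsilyl chloride 8, CC(C)(C)[Si](C)(C)Cl
Why: Silylation of the phenol; a free phenolic O–H would quench the triplet aldehyde of the next step by hydrogen transfer.

Step 7
Reactants: 3 3-methoxy-4,5-bis(pivaloyloxy)benzaldehyde; 13 ring A aryl vinyl ether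
Product: 14 racemic cis-2-[3-methoxy-4,5-bis(pivaloyloxy)phenyl]-3-[2-(TBS-oxy)-4-(TBS-oxymethyl)-6-methoxyphenoxy]oxetane
Conditions: 13 (2 equiv, excess recovered), degassed benzene (0.05 M in 3), hν 350 nm (Pyrex), 10 °C; chromatography on Et3N-buffered silica
Reagents that add atoms: none
Why: Light of 350 nm reaches only the n→π* band of 3; after intersystem crossing the electrophilic oxygen of the triplet aldehyde adds to the terminal carbon of the electron-rich vinyl ether, giving a triplet 1,4-biradical with one centre at the benzylic carbon and one at the aryloxy-bearing carbon. After spin inversion the two radical centres combine, which forms the Cα–Cβ bond and closes the oxetane; the ring is closed by biradical recombination, not by a polar exo or endo cyclisation. The closest known reaction type is the Paternò–Büchi photocycloaddition of aromatic aldehydes with enol ethers to 3-alkoxy-2-aryloxetanes. The 3-aryloxy regiochemistry is secured by the stability of the α-aryloxy radical over the primary radical that attack at the internal carbon would give; any acetal-type 2-aryloxy isomer is acid-labile and is removed on chromatography. Cα and Cβ are both created here and their relative configuration is fixed at ring closure, where the geometry needed for spin inversion in the biradical is expected to favour the cis arrangement of aryl and aryloxy groups, though not exclusively, so the trans isomer is separated. Nothing controls the absolute sense, so 14 is racemic and is resolved in step 8. The acyloxy groups keep the reactive triplet of 3 n,π*-like, light above 340 nm avoids photo-Fries rearrangement of the pivalates and direct excitation of the arene of 13, and the excess of 13 outruns hydrogen abstraction and pinacol coupling.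

Step 8
Reactants: 14 racemic cis-oxetane
Product: 15 (2R,3R)-2-[3-methoxy-4,5-bis(pivaloyloxy)phenyl]-3-[2-(TBS-oxy)-4-(TBS-oxymethyl)-6-methoxyphenoxy]oxetane
Conditions: preparative SFC on amylose tris(3,5-dimethylphenylcarbamate), CO2/i-PrOH
Reagents that add atoms: none
Why: Resolution by chromatography on a chiral stationary phase; no bond is made or broken, the (2R,3R) enantiomer is collected and both stereocentres are thereby fixed in the absolute sense.

Step 9
Reactants: 15 (2R,3R)-oxetane
Product: 16 (2R,3R)-2-[3-methoxy-4,5-bis(pivaloyloxy)phenyl]-3-[2-hydroxy-4-(TBS-oxymethyl)-6-methoxyphenoxy]oxetane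
Conditions: KHF2 (2.5 equiv), MeOH, rt
Reagents that add atoms: none
Why: Bifluoride desilylation that is selective for aryl silyl ethers; the benzylic alkyl silyl ether and the hindered aryl pivalates react far more slowly. Any early ring expansion in this mildly acidic medium only anticipates step 10.

Step 10
Reactants: 16 oxetane phenol
Product: 17 (2S,3R)-2-[3-methoxy-4,5-bis(pivaloyloxy)phenyl]-3-(hydroxymethyl)-5-methoxy-7-(TBS-oxymethyl)-2,3-dihydro-1,4-benzodioxine
Conditions: (PhO)2P(O)OH (10 mol%), 4 Å molecular sieves, CH2Cl2, 0 °C to rt
Reagents that add atoms: none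
Why: Acid-catalysed intramolecular ring opening of an oxetane by a phenol (strain-release 6-exo-tet etherification); the acid activates the oxetane oxygen and the phenol attacks benzylic Cα from the back, so Cα is inverted (R to S), Cβ is untouched and the cis-oxetane becomes the cis-benzodioxane with Cγ–OH set free. The acyl-deactivated ring C keeps the displacement concerted, and the benzylic C–O bond is the more polarised of the two oxetane C–O bonds, which directs attack to Cα and not to Cγ.

Step 11
Reactants: 17 benzodioxane silyl ether
Product: 18 (2S,3R)-2-[3-methoxy-4,5-bis(pivaloyloxy)phenyl]-3,7-bis(hydroxymethyl)-5-methoxy-2,3-dihydro-1,4-benzodioxine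
Conditions: TBAF (Bu4NF)/AcOH (1:1, 3 equiv), THF, 0 °C to rt
Reagents that add atoms: none
Why: Buffered fluoride desilylation of the primary benzylic silyl ether; the acetic acid keeps the medium non-basic, so the aryl pivalates are neither cleaved nor transferred.

Step 12
Reactants: 18 diol
Product: 19 (2S,3R)-2-[3-methoxy-4,5-bis(pivaloyloxy)phenyl]-3-(hydroxymethyl)-5-methoxy-2,3-dihydro-1,4-benzodioxine-7-carbaldehyde
Conditions: activated MnO2 (15 equiv), CH2Cl2, rt
Reagents that add atoms: none
Why: MnO2 oxidises benzylic alcohols chemoselectively; the saturated primary alcohol at Cγ is left alone.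

Step 13
Reactants: 19 aldehyde; 20 methyl (triphenylphosphoranylidene)acetate
Product: 21 methyl (E)-3-{(2S,3R)-2-[3-methoxy-4,5-bis(pivaloyloxy)phenyl]-3-(hydroxymethyl)-5-methoxy-2,3-dihydro-1,4-benzodioxin-7-yl}prop-2-enoate
Conditions: Ph3P=CHCO2Me (1.3 equiv), toluene, 70 °C
Reagents that add atoms: methyl (triphenylphosphoranylidene)acetate 20, COC(=O)C=P(c1ccccc1)(c1ccccc1)c1ccccc1
Why: Wittig olefination with a stabilised ylide, which is E-selective and tolerates the free hydroxyl and the aryl esters.

Step 14
Reactants: 21 methyl cinnamate bis-pivalate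
Product: 22 (2S,3R)-2-(3,4-dihydroxy-5-methoxyphenyl)-3-(hydroxymethyl)-7-[(E)-3-hydroxyprop-1-enyl]-5-methoxy-2,3-dihydro-1,4-benzodioxine (CNP0174261.1)
Conditions: DIBAL-H (i-Bu2AlH, 9 equiv), CH2Cl2, −78 to −20 °C; MeOH, then degassed aq. citric acid, Ar
Reagents that add atoms: none
Why: Hydride reduction that gives 1,2-reduction of the enoate to the allylic alcohol and reductive cleavage of both aryl pivalates in one flask. Low temperature, covalent aluminium phenoxides and a weakly acidic oxygen-free work-up protect the cis p-hydroxybenzyl aryl ether from the quinone methide pathway and the catechol from oxidation.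

## Compound list

1 | 5-hydroxyvanillin (3,4-dihydroxy-5-methoxybenzaldehyde) | COc1cc(C=O)cc(O)c1O | starting material
2 | pivaloyl chloride | CC(C)(C)C(=O)Cl | starting material
3 | 3-methoxy-4,5-bis(pivaloyloxy)benzaldehyde | COc1cc(C=O)cc(OC(=O)C(C)(C)C)c1OC(=O)C(C)(C)C | intermediate
4 | 5-bromovanillin (3-bromo-4-hydroxy-5-methoxybenzaldehyde) | COc1cc(C=O)cc(Br)c1O | starting material
5 | vinyl acetate | CC(=O)OC=C | starting material
6 | 3-bromo-5-methoxy-4-(vinyloxy)benzaldehyde | C=COc1c(OC)cc(C=O)cc1Br | intermediate
7 | [3-bromo-5-methoxy-4-(vinyloxy)phenyl]methanol | C=COc1c(OC)cc(CO)cc1Br | intermediate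
8 | tert-butyldimethylsilyl chloride | CC(C)(C)[Si](C)(C)Cl | starting material
9 | 3-bromo-5-methoxy-4-(vinyloxy)benzyl TBS ether | C=COc1c(OC)cc(CO[Si](C)(C)C(C)(C)C)cc1Br | intermediate
10 | aryllithium from 9, lithium in place of bromine (not isolated) | C=COc1c(OC)cc(CO[Si](C)(C)C(C)(C)C)cc1[Li] | intermediate
11 | dimethyl arylboronate from 10 (not isolated) | C=COc1c(OC)cc(CO[Si](C)(C)C(C)(C)C)cc1B(OC)OC | intermediate
12 | 5-(TBS-oxymethyl)-3-methoxy-2-(vinyloxy)phenol | C=COc1c(OC)cc(CO[Si](C)(C)C(C)(C)C)cc1O | intermediate
13 | 3-(TBS-oxy)-5-methoxy-4-(vinyloxy)benzyl TBS ether (ring A aryl vinyl ether) | C=COc1c(OC)cc(CO[Si](C)(C)C(C)(C)C)cc1O[Si](C)(C)C(C)(C)C | intermediate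
14 | racemic cis-2-[3-methoxy-4,5-bis(pivaloyloxy)phenyl]-3-[2-(TBS-oxy)-4-(TBS-oxymethyl)-6-methoxyphenoxy]oxetane (racemate; the (2R,3R) enantiomer is drawn) | COc1cc([C@@H]2[C@H](Oc3c(OC)cc(CO[Si](C)(C)C(C)(C)C)cc3O[Si](C)(C)C(C)(C)C)CO2)cc(OC(=O)C(C)(C)C)c1OC(=O)C(C)(C)C | intermediate
15 | (2R,3R)-2-[3-methoxy-4,5-bis(pivaloyloxy)phenyl]-3-[2-(TBS-oxy)-4-(TBS-oxymethyl)-6-methoxyphenoxy]oxetane (single enantiomer, cis) | COc1cc([C@@H]2[C@H](Oc3c(OC)cc(CO[Si](C)(C)C(C)(C)C)cc3O[Si](C)(C)C(C)(C)C)CO2)cc(OC(=O)C(C)(C)C)c1OC(=O)C(C)(C)C | intermediate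
16 | (2R,3R)-2-[3-methoxy-4,5-bis(pivaloyloxy)phenyl]-3-[2-hydroxy-4-(TBS-oxymethyl)-6-methoxyphenoxy]oxetane | COc1cc([C@@H]2[C@H](Oc3c(OC)cc(CO[Si](C)(C)C(C)(C)C)cc3O)CO2)cc(OC(=O)C(C)(C)C)c1OC(=O)C(C)(C)C | intermediate
17 | (2S,3R)-2-[3-methoxy-4,5-bis(pivaloyloxy)phenyl]-3-(hydroxymethyl)-5-methoxy-7-(TBS-oxymethyl)-2,3-dihydro-1,4-benzodioxine (cis) | COc1cc([C@@H]2Oc3cc(CO[Si](C)(C)C(C)(C)C)cc(OC)c3O[C@@H]2CO)cc(OC(=O)C(C)(C)C)c1OC(=O)C(C)(C)C | intermediate
18 | (2S,3R)-2-[3-methoxy-4,5-bis(pivaloyloxy)phenyl]-3,7-bis(hydroxymethyl)-5-methoxy-2,3-dihydro-1,4-benzodioxine | COc1cc([C@@H]2Oc3cc(CO)cc(OC)c3O[C@@H]2CO)cc(OC(=O)C(C)(C)C)c1OC(=O)C(C)(C)C | intermediate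
19 | (2S,3R)-2-[3-methoxy-4,5-bis(pivaloyloxy)phenyl]-3-(hydroxymethyl)-5-methoxy-2,3-dihydro-1,4-benzodioxine-7-carbaldehyde | COc1cc([C@@H]2Oc3cc(C=O)cc(OC)c3O[C@@H]2CO)cc(OC(=O)C(C)(C)C)c1OC(=O)C(C)(C)C | intermediate
20 | methyl (triphenylphosphoranylidene)acetate | COC(=O)C=P(c1ccccc1)(c1ccccc1)c1ccccc1 | starting material
21 | methyl (E)-3-{(2S,3R)-2-[3-methoxy-4,5-bis(pivaloyloxy)phenyl]-3-(hydroxymethyl)-5-methoxy-2,3-dihydro-1,4-benzodioxin-7-yl}prop-2-enoate | COc1cc([C@@H]2Oc3cc(/C=C/C(=O)OC)cc(OC)c3O[C@@H]2CO)cc(OC(=O)C(C)(C)C)c1OC(=O)C(C)(C)C | intermediate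
22 | (2S,3R)-2-(3,4-dihydroxy-5-methoxyphenyl)-3-(hydroxymethyl)-7-[(E)-3-hydroxyprop-1-enyl]-5-methoxy-2,3-dihydro-1,4-benzodioxine (CNP0174261.1) | COc1cc([C@@H]2Oc3cc(/C=C/CO)cc(OC)c3O[C@@H]2CO)cc(O)c1O | target

## Step count and least certain steps

Total step count: 14 (the resolution counted as step 8). Longest linear sequence: 13 steps (4 to 22, steps 2 to 14); the branch 1 to 3 is one step.

**Step 7 (key step).** What may go wrong:
- unproductive charge-transfer quenching of the triplet aldehyde by the electron-rich arene of 13;
- a slow addition because the meta-methoxy group mixes π,π* character into the triplet;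
- hydrogen abstraction from the benzylic ether CH2;
- a cis/trans and regioisomer distribution that erodes the supply of the cis isomer.

Fallback, from 13 and 3, back at 15. It builds the same oxetane by ionic chemistry.
- Hydroboration of the vinyl ether of 13 (9-BBN, THF; NaBO3·4H2O) would give 2-[2-(TBS-oxy)-4-(TBS-oxymethyl)-6-methoxyphenoxy]ethanol F1.
- Oxidation (TEMPO, PhI(OAc)2, MeCN/H2O) would give the aryloxyacetic acid F2.
- The mixed anhydride with 2, then N-lithiated (S)-4-benzyl-2-oxazolidinone, would give the imide F3.
- Its boron enolate (Bu2BOTf, i-Pr2NEt, CH2Cl2, −78 °C) would add to 3 in an Evans syn glycolate aldol to give the (2S,3R)-aldol adduct F4.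
- NaBH4 in THF/H2O would remove the auxiliary reductively to the syn-(1R,2R)-1,3-diol F5.
- TsCl/pyridine at the primary hydroxyl would give the primary tosylate F6, and NaH in THF would close the oxetane by 4-exo-tet Williamson etherification with retention at both centres.
- This gives 15 as a single enantiomer, so step 8 would fall away as well.

**Step 10.** What may go wrong:
- attack of the phenol at the unsubstituted oxetane carbon Cγ (also a 6-exo closure), which would put the aryl carbinol outside ring B;
- ionisation at Cα before the phenol arrives, which would erode the cis configuration.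

Fallback, from 3 and 13 by way of diol F5 (made as above), back at 18. It bypasses the oxetane.
- 8 with imidazole at −20 °C silylates the primary hydroxyl to the primary silyl ether F7.
- KHF2/MeOH frees the ring A phenol to give the phenol F8.
- PPh3/DIAD (Mitsunobu) closes ring B by displacement at Cα with inversion. The only free alcohol is the benzylic one, so the regiochemistry is unambiguous. This gives the bis-silylated cis-benzodioxane F9.
- The conditions of step 11 remove both alkyl silyl ethers and give 18.

**Step 8.** What may go wrong: insufficient separation of the enantiomers at preparative loading, so that throughput collapses.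

Fallback, from 14, back at 17.
- The racemate is taken through steps 9 and 10 to the racemic oxetane phenol F10 and the racemic benzodioxane alcohol F11.
- Burkholderia cepacia lipase with 5 in t-BuOMe acylates one enantiomer of the primary alcohol, and alcohol and acetate are separated on silica.
- If the (2S,3R) alcohol is the slow-reacting one, it is 17.
- If it is the fast one, its acetate F12 is deacetylated by the same lipase with n-BuOH, which returns 17.

**Step 2.** What may go wrong: acetyl transfer instead of vinyl transfer, or low conversion, because the phenol of 4 is hindered and acidic.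

Fallback, from 4, back at 7.
- O-alkylation with excess 1,2-dibromoethane (K2CO3, DMF, 60 °C) gives 3-bromo-4-(2-bromoethoxy)-5-methoxybenzaldehyde F13.
- NaBH4 gives [3-bromo-4-(2-bromoethoxy)-5-methoxyphenyl]methanol F14.
- t-BuOK (2.2 equiv) in THF at 0 °C eliminates HBr to give 7.

## Further compounds

F1 | step 7 | 2-[2-(TBS-oxy)-4-(TBS-oxymethyl)-6-methoxyphenoxy]ethanol | OCCOc1c(OC)cc(CO[Si](C)(C)C(C)(C)C)cc1O[Si](C)(C)C(C)(C)C
F2 | step 7 | [2-(TBS-oxy)-4-(TBS-oxymethyl)-6-methoxyphenoxy]acetic acid | OC(=O)COc1c(OC)cc(CO[Si](C)(C)C(C)(C)C)cc1O[Si](C)(C)C(C)(C)C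
F3 | step 7 | (S)-4-benzyl-3-{[2-(TBS-oxy)-4-(TBS-oxymethyl)-6-methoxyphenoxy]acetyl}oxazolidin-2-one | O=C(COc1c(OC)cc(CO[Si](C)(C)C(C)(C)C)cc1O[Si](C)(C)C(C)(C)C)N1[C@@H](Cc2ccccc2)COC1=O
F4 | step 7 | (S)-4-benzyl-3-{(2S,3R)-2-[2-(TBS-oxy)-4-(TBS-oxymethyl)-6-methoxyphenoxy]-3-hydroxy-3-[3-methoxy-4,5-bis(pivaloyloxy)phenyl]propanoyl}oxazolidin-2-one | O=C([C@@H](Oc1c(OC)cc(CO[Si](C)(C)C(C)(C)C)cc1O[Si](C)(C)C(C)(C)C)[C@H](O)c1cc(OC)c(OC(=O)C(C)(C)C)c(OC(=O)C(C)(C)C)c1)N1[C@@H](Cc2ccccc2)COC1=O
F5 | step 7 | (1R,2R)-2-[2-(TBS-oxy)-4-(TBS-oxymethyl)-6-methoxyphenoxy]-1-[3-methoxy-4,5-bis(pivaloyloxy)phenyl]propane-1,3-diol (syn) | OC[C@@H](Oc1c(OC)cc(CO[Si](C)(C)C(C)(C)C)cc1O[Si](C)(C)C(C)(C)C)[C@H](O)c1cc(OC)c(OC(=O)C(C)(C)C)c(OC(=O)C(C)(C)C)c1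
F6 | step 7 | primary p-toluenesulfonate of F5 | Cc1ccc(cc1)S(=O)(=O)OC[C@@H](Oc1c(OC)cc(CO[Si](C)(C)C(C)(C)C)cc1O[Si](C)(C)C(C)(C)C)[C@H](O)c1cc(OC)c(OC(=O)C(C)(C)C)c(OC(=O)C(C)(C)C)c1
F7 | step 10 | primary TBS ether of F5 | CC(C)(C)[Si](C)(C)OC[C@@H](Oc1c(OC)cc(CO[Si](C)(C)C(C)(C)C)cc1O[Si](C)(C)C(C)(C)C)[C@H](O)c1cc(OC)c(OC(=O)C(C)(C)C)c(OC(=O)C(C)(C)C)c1
F8 | step 10 | F7 with the ring A phenol free | CC(C)(C)[Si](C)(C)OC[C@@H](Oc1c(OC)cc(CO[Si](C)(C)C(C)(C)C)cc1O)[C@H](O)c1cc(OC)c(OC(=O)C(C)(C)C)c(OC(=O)C(C)(C)C)c1
F9 | step 10 | (2S,3R)-2-[3-methoxy-4,5-bis(pivaloyloxy)phenyl]-3,7-bis(TBS-oxymethyl)-5-methoxy-2,3-dihydro-1,4-benzodioxine | COc1cc([C@@H]2Oc3cc(CO[Si](C)(C)C(C)(C)C)cc(OC)c3O[C@@H]2CO[Si](C)(C)C(C)(C)C)cc(OC(=O)C(C)(C)C)c1OC(=O)C(C)(C)C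
F10 | step 8 | racemic 16 (racemate; the (2R,3R) enantiomer is drawn) | COc1cc([C@@H]2[C@H](Oc3c(OC)cc(CO[Si](C)(C)C(C)(C)C)cc3O)CO2)cc(OC(=O)C(C)(C)C)c1OC(=O)C(C)(C)C
F11 | step 8 | racemic 17 (racemate; the (2S,3R) enantiomer is drawn) | COc1cc([C@@H]2Oc3cc(CO[Si](C)(C)C(C)(C)C)cc(OC)c3O[C@@H]2CO)cc(OC(=O)C(C)(C)C)c1OC(=O)C(C)(C)C
F12 | step 8 | (2S,3R)-acetate of 17 (3-acetoxymethyl) | COc1cc([C@@H]2Oc3cc(CO[Si](C)(C)C(C)(C)C)cc(OC)c3O[C@@H]2COC(C)=O)cc(OC(=O)C(C)(C)C)c1OC(=O)C(C)(C)C
F13 | step 2 | 3-bromo-4-(2-bromoethoxy)-5-methoxybenzaldehyde | COc1cc(C=O)cc(Br)c1OCCBr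
F14 | step 2 | [3-bromo-4-(2-bromoethoxy)-5-methoxyphenyl]methanol | COc1cc(CO)cc(Br)c1OCCBr
A1 | alternative 1 | cis-2-aryl-3-(hydroxymethyl)-1,4-benzodioxane methyl cinnamate, ring C bis-MOM | COc1cc([C@@H]2Oc3cc(/C=C/C(=O)OC)cc(OC)c3O[C@@H]2CO)cc(OCOC)c1OCOC
A2 | alternative 1 | epoxy phenol: Cα aryl ether of ring A with a terminal Cβ–Cγ epoxide and a free ring A phenol | COc1cc([C@H](Oc2cc(/C=C/C(=O)OC)cc(OC)c2O)[C@@H]2CO2)cc(OCOC)c1OCOC
A3 | alternative 2 | cis-2-aryl-3-(TBS-oxymethyl)-1,4-benzodioxane dimethyl acetal, ring C bis-MOM | COc1cc([C@@H]2Oc3cc(C(OC)OC)cc(OC)c3O[C@@H]2CO[Si](C)(C)C(C)(C)C)cc(OCOC)c1OCOC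
A4 | alternative 2 | anti bromo alcohol: Cα carbinol, Cβ ether of the 5-bromovanillin-derived ring A | COc1cc([C@H](O)[C@@H](CO[Si](C)(C)C(C)(C)C)Oc2c(Br)cc(C(OC)OC)cc2OC)cc(OCOC)c1OCOC
A5 | alternative 3 | cis-2-aryl-3-(methoxymethoxymethyl)-1,4-benzodioxane aldehyde, ring C bis-MOM | COc1cc([C@@H]2Oc3cc(C=O)cc(OC)c3O[C@@H]2COCOC)cc(OCOC)c1OCOC
A6 | alternative 3 | trans-(2R,3R)-3-[3-methoxy-4,5-bis(methoxymethoxy)phenyl]glycidol MOM ether | COCOC[C@H]1O[C@@H]1c1cc(OC)c(OCOC)c(OCOC)c1
A7 | alternative 3 | 4-bromo-3-hydroxy-5-methoxybenzaldehyde | COc1cc(C=O)cc(O)c1Br
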